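**Retrosynthetic overview**
1. The last operation joins two halves at the carbinol carbon of ring A. A core CH2–cerium reagent adds equatorially to (R)-4-bromo-3,3-dimethylcyclohexanone. That ketone is made in the same flask by the ring closure CH2–CMe2.
2. Enabling feature: in ring A the CHBr carbon is vicinal to CMe2, and the carbinol carbon is 1,3 to CMe2 across the CH2. Ring A is therefore the retron of a bromonium ion opened at its tertiary carbon by the CH2 end of a ketone enol. Both partners are stored in one temporary ring, a 6-methylidene-oxane whose O–CMe2 bond lies anti-periplanar to C–Br.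
3. The oxane comes from ethyl 5-methylhex-4-enoate: Shi epoxidation, bromide opening with inversion, lactonisation, Petasis methylenation.
4. Core: Birch reductive alkylation of 3-methylbenzoic acid (ring C, quaternary C3a) and resolution. A gold enyne/carboxyl cascade then builds rings B and D at once. Hydroboration sets C1, radical hydrobromination sets C4, and iodination follows.
5. Ring order: C (from the arene), then B + D (cascade); separately the temporary oxane, then A (key step).

Key step: step 13

Remark on locants: the core uses hydrindane numbering (C1–C3 ring B, C3a, C4–C7 ring C, C7a). Ring D is the lactone C3a–C(=O)–O–C7. Ring A is the cyclohexanol.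
The enantiomer of 1-phenylethylamine whose salt with the (R)-acid is the less soluble one is assigned by a test crystallisation.
Assumption: the L-fructose-derived enantiomer of the Shi ketone is taken to give the (S)-epoxide, the mirror image of the (R)-epoxides that the D-fructose-derived ketone gives with 2-methylalk-2-enes.

Step 1
Reactants: 1 3-methylbenzoic acid; 2 (4-bromobut-1-yn-1-yl)trimethylsilane
Product: 4 rac-1-(but-3-yn-1-yl)-3-methylcyclohexa-2,5-diene-1-carboxylic acid, via silylalkyne acid 3 (not isolated)
Conditions: Li, NH3/THF, −78 °C; isoprene; 2; NH3 off; K2CO3 (cat.), MeOH, rt; 1 M HCl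
Reagents that add atoms: none
Why: Birch reduction gives the dienediolate, which the primary bromide alkylates at the ipso carbon (Birch reductive alkylation) to build the quaternary carbon as a racemate, and methanolysis then removes the alkyne silyl group.

Step 2
Reactants: 4 rac-1-(but-3-yn-1-yl)-3-methylcyclohexa-2,5-diene-1-carboxylic acid; 5 1-phenylethylamine (enantiomer depositing the salt of the (R)-acid)
Product: 6 1-phenylethylammonium (R)-1-(but-3-yn-1-yl)-3-methylcyclohexa-2,5-diene-1-carboxylate
Conditions: 5 (0.5 equiv), EtOAc, 60 °C to rt; recrystallise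
Reagents that add atoms: none
Why: Classical resolution through diastereomeric ammonium carboxylate salts (half-equivalent method) should deposit the salt of the (R)-acid and so fixes the quaternary centre from which all other core centres derive.

Step 3
Reactants: 6 1-phenylethylammonium (R)-carboxylate salt
Product: 7 (R)-1-(but-3-yn-1-yl)-3-methylcyclohexa-2,5-diene-1-carboxylic acid
Conditions: 1 M HCl, Et2O, 0 °C
Reagents that add atoms: none
Why: Acid–base liberation of the carboxylic acid from its salt leaves the stereocentre untouched.

Step 4
Reactants: 7 (R)-1-(but-3-yn-1-yl)-3-methylcyclohexa-2,5-diene-1-carboxylic acid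
Product: 8 tricyclic diene lactone (3aR,7S,7aS): cis-hydrindene with exocyclic methylene at C1, C4=C5 double bond, methyl at C7, C3a carboxyl lactonised onto C7
Conditions: [(t-Bu)2(biphenyl-2-yl)P]Au(NCMe)SbF6 (3 mol %), CH2Cl2, −20 °C to rt
Reagents that add atoms: none
Why: This is a monovalent-gold-catalysed 5-exo-dig cyclisation of the 1,6-enyne terminated by the carboxylic acid (acyloxycyclisation), in which the trisubstituted alkene attacks the activated alkyne from the face carrying the butynyl chain and the carboxyl group on the opposite face traps the tertiary cation, so this anti addition fixes C7a and C7 relative to C3a and protodeauration leaves the exocyclic methylene.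

Step 5
Reactants: 8 tricyclic diene lactone
Product: 10 (1S,3aR,7S,7aS)-1-(hydroxymethyl) alkene lactone, via alkyl-9-BBN adduct 9 (not isolated)
Conditions: 9-BBN (1.1 equiv), THF, 0 °C to rt; H2O2, aq NaOAc, 0 °C
Reagents that add atoms: hydrogen peroxide, OO; 9-BBN, [H]B1C2CCCC1CCC2 (its boron stays only in 9)
Why: In this hydroboration–oxidation 9-BBN takes the 1,1-disubstituted alkene in preference to the hindered ring alkene and approaches from the open face bearing C7a–H, so hydrogen enters C1 cis to C7a–H and the CH2OH group is pushed over ring C.

Step 6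
Reactants: 10 (1S,3aR,7S,7aS)-1-(hydroxymethyl) alkene lactone
Product: 11 (1S,3aR,4R,7S,7aS)-4-bromo-1-(hydroxymethyl)-7-methylhydrindane-3a,7-carbolactone
Conditions: Co(acac)2 (30 mol %), t-BuOOH (30 mol %), Et3SiH, TsBr, CH2Cl2/n-PrOH, rt
Reagents that add atoms: 4-toluenesulfonyl bromide, Cc1ccc(cc1)S(=O)(=O)Br
Why: Proposed new method: a cobalt hydride formed from Co(acac)2, t-BuOOH and Et3SiH should transfer a hydrogen atom to C5, the alkene carbon remote from quaternary C3a, and the C4 radical should take bromine from TsBr on the lactone face because the C1 hydroxymethyl group covers the other face, giving the equatorial (4R)-bromide; the closest known reaction is the cobalt-catalysed hydrogen-atom-transfer hydrobromination and hydrochlorination of mono-, 1,1-di- and trisubstituted alkenes with sulfonyl halides, not yet shown for a 1,2-disubstituted ring alkene whose regiochemistry rests on steric bias alone.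

Step 7
Reactants: 11 bromo alcohol
Product: 12 (1S,3aR,4R,7S,7aS)-4-bromo-1-(iodomethyl)-7-methylhydrindane-3a,7-carbolactone
Conditions: I2, PPh3, imidazole, CH2Cl2, 0 °C to rt
Reagents that add atoms: iodine, [I][I]
Why: Appel-type iodination of the primary alcohol (SN2 at CH2) touches neither the neopentyl secondary bromide nor any stereocentre.

Step 8
Reactants: 13 2-methylbut-3-en-2-ol; 14 triethyl orthoacetate
Product: 15 ethyl 5-methylhex-4-enoate
Conditions: EtCO2H (cat.), 140 °C, EtOH distilled off
Reagents that add atoms: none
Why: Johnson–Claisen rearrangement of the tertiary allylic alcohol gives the gamma,delta-unsaturated ester with the trisubstituted alkene; no stereocentre is formed.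

Step 9
Reactants: 15 ethyl 5-methylhex-4-enoate
Product: 16 ethyl 3-[(2S)-3,3-dimethyloxiran-2-yl]propanoate
Conditions: ent-Shi ketone (L-fructose-derived, 30 mol %), Oxone, K2CO3, Bu4NHSO4, MeCN/dimethoxymethane, aq borate/EDTA buffer, 0 °C
Reagents that add atoms: potassium peroxymonosulfate (active part of Oxone), [K+].[O-]S(=O)(=O)OO
Why: Shi epoxidation (chiral dioxirane, spiro transition state) of the trisubstituted alkene sets the secondary epoxide carbon as (S) under catalyst control.

Step 10
Reactants: 16 ethyl 3-[(2S)-3,3-dimethyloxiran-2-yl]propanoate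
Product: 17 ethyl (4R)-4-bromo-5-hydroxy-5-methylhexanoate
Conditions: Li2NiBr4, THF, 0 °C; pH 7 buffer
Reagents that add atoms: dilithium tetrabromonickelate, [Li+].[Li+].[Ni+2].[Br-].[Br-].[Br-].[Br-]
Why: The soft bromide of Li2NiBr4 opens the epoxide by SN2 at the less substituted carbon with inversion, giving the (R)-bromide next to the tertiary alcohol.

Step 11
Reactants: 17 ethyl (4R)-4-bromo-5-hydroxy-5-methylhexanoate
Product: 18 (5R)-5-bromo-6,6-dimethyloxan-2-one
Conditions: TsOH·H2O (cat.), toluene, 80 °C
Reagents that add atoms: none
Why: Acid-catalysed transesterification closes the six-membered lactone (6-exo-trig) with the tertiary alcohol and leaves the C–Br centre untouched.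

Step 12
Reactants: 18 (5R)-5-bromo-6,6-dimethyloxan-2-one
Product: 19 (3R)-3-bromo-2,2-dimethyl-6-methylideneoxane
Conditions: Cp2TiMe2, toluene, 70 °C, dark; basic alumina
Reagents that add atoms: dimethyltitanocene, [CH3-].[CH3-].[Ti+4].c1cc[cH-]c1.c1cc[cH-]c1
Why: Petasis methylenation of the lactone carbonyl gives the exocyclic enol ether under conditions that are neither basic nor acidic and spare the secondary bromide.

Step 13
Reactants: 19 (3R)-3-bromo-2,2-dimethyl-6-methylideneoxane; 12 core iodide
Product: 23 target CNP0282702.1, (1R,4R)-4-bromo-1-{[(1R,3aR,4R,7S,7aS)-4-bromo-7-methylhydrindane-3a,7-carbolacton-1-yl]methyl}-3,3-dimethylcyclohexan-1-ol, via bromoketone 20 (not isolated), via alkyllithium 21 (not isolated), via alkylcerium dichloride 22 (not isolated)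
Conditions: 19: TMSOTf (10 mol %), 2,6-di-tert-butyl-4-methylpyridine (15 mol %), CH2Cl2, −78 to −30 °C; 12: t-BuLi (2 equiv), Et2O/pentane, −78 °C, then CeCl3, THF, −78 °C; solution of 20 added to 22, −78 °C; aq NH4Cl
Reagents that add atoms: t-BuLi, [Li]C(C)(C)C (lithium of 21 only); CeCl3, [Ce+3].[Cl-].[Cl-].[Cl-] (cerium and chlorine of 22 only)
Why: Proposed new method: TMSOTf silylates the ring oxygen of 19, the O–CMe2 bond ionises with help from the anti-periplanar equatorial bromine, and the bromonium ion/silyl enol ether pair collapses through a chair when the enol CH2 attacks the CMe2 carbon, which forms the CH2–CMe2 bond, gives ketone 20 and hands the silyl cation to the next molecule of 19. The closest known reactions are the Petasis–Ferrier and related Lewis-acid O-to-C rearrangements of cyclic enol ethers, the Lewis-acid tert-alkylation of silyl enol ethers, and the stereospecific capture of bromonium ions released from beta-bromo leaving groups. Ring A closes 6-endo-trig at the enol double bond with opening of the bromonium ion at its tertiary carbon, so both bromonium carbons end in the ring; return of oxygen to CMe2 only regenerates 19, whereas C-attack is irreversible. The CHBr centre is not touched (bromine never leaves its carbon) and ends equatorial; the new carbinol centre is set in the second stage, where the axial methyl of CMe2 blocks axial approach and 22 adds equatorially, putting OH axial and cis to bromine (1R). The step needs C- over O-recombination without proton loss or enol ether isomerisation (secured by bromine bridging, low temperature and the hindered pyridine), and ketone over lactone or C–Br attack by 22 (secured by the low basicity of the trivalent cerium reagent, the pivalate-like hindrance of the lactone and the neopentyl position of both bromides).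

**Compound list**
1 | 3-methylbenzoic acid | Cc1cccc(c1)C(=O)O | starting material
2 | (4-bromobut-1-yn-1-yl)trimethylsilane | C[Si](C)(C)C#CCCBr | starting material
3 | rac-3-methyl-1-[4-(trimethylsilyl)but-3-yn-1-yl]cyclohexa-2,5-diene-1-carboxylic acid | C[Si](C)(C)C#CCCC1(C(=O)O)C=CCC(C)=C1 | intermediate
4 | rac-1-(but-3-yn-1-yl)-3-methylcyclohexa-2,5-diene-1-carboxylic acid | C#CCCC1(C(=O)O)C=CCC(C)=C1 | intermediate
5 | 1-phenylethylamine (one enantiomer; amine configuration not encoded in the SMILES of 5 and 6) | CC(N)c1ccccc1 | starting material
6 | 1-phenylethylammonium (R)-1-(but-3-yn-1-yl)-3-methylcyclohexa-2,5-diene-1-carboxylate | C#CCC[C@@]1(C(=O)[O-])C=CCC(C)=C1.CC([NH3+])c1ccccc1 | intermediate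
7 | (R)-1-(but-3-yn-1-yl)-3-methylcyclohexa-2,5-diene-1-carboxylic acid | C#CCC[C@@]1(C(=O)O)C=CCC(C)=C1 | intermediate
8 | (3aR,7S,7aS) tricyclic diene lactone (C1 methylidene, C4=C5) | C=C1CC[C@@]23C(=O)O[C@@](C)(CC=C2)[C@@H]13 | intermediate
9 | B-alkyl-9-BBN adduct of 8 | C(B1C2CCCC1CCC2)[C@H]1CC[C@@]23C(=O)O[C@@](C)(CC=C2)[C@@H]13 | intermediate
10 | (1S,3aR,7S,7aS)-1-(hydroxymethyl) alkene lactone | OC[C@H]1CC[C@@]23C(=O)O[C@@](C)(CC=C2)[C@@H]13 | intermediate
11 | (1S,3aR,4R,7S,7aS)-4-bromo-1-(hydroxymethyl)-7-methylhydrindane-3a,7-carbolactone | OC[C@H]1CC[C@@]23C(=O)O[C@@](C)(CC[C@H]2Br)[C@@H]13 | intermediate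
12 | (1S,3aR,4R,7S,7aS)-4-bromo-1-(iodomethyl)-7-methylhydrindane-3a,7-carbolactone | IC[C@H]1CC[C@@]23C(=O)O[C@@](C)(CC[C@H]2Br)[C@@H]13 | intermediate
13 | 2-methylbut-3-en-2-ol | CC(C)(O)C=C | starting material
14 | triethyl orthoacetate | CCOC(C)(OCC)OCC | starting material
15 | ethyl 5-methylhex-4-enoate | CCOC(=O)CCC=C(C)C | intermediate
16 | ethyl 3-[(2S)-3,3-dimethyloxiran-2-yl]propanoate | CCOC(=O)CC[C@@H]1OC1(C)C | intermediate
17 | ethyl (4R)-4-bromo-5-hydroxy-5-methylhexanoate | CCOC(=O)CC[C@@H](Br)C(C)(C)O | intermediate
18 | (5R)-5-bromo-6,6-dimethyloxan-2-one | CC1(C)OC(=O)CC[C@H]1Br | intermediate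
19 | (3R)-3-bromo-2,2-dimethyl-6-methylideneoxane | CC1(C)OC(=C)CC[C@H]1Br | intermediate
20 | (4R)-4-bromo-3,3-dimethylcyclohexan-1-one | CC1(C)CC(=O)CC[C@H]1Br | intermediate
21 | core alkyllithium (CH2Li at C1) | [Li]C[C@H]1CC[C@@]23C(=O)O[C@@](C)(CC[C@H]2Br)[C@@H]13 | intermediate
22 | core alkylcerium dichloride (CH2CeCl2 at C1) | Cl[Ce](Cl)C[C@H]1CC[C@@]23C(=O)O[C@@](C)(CC[C@H]2Br)[C@@H]13 | intermediate
23 | CNP0282702.1 | CC1(C)C[C@](O)(C[C@H]2CC[C@@]34C(=O)O[C@@](C)(CC[C@H]3Br)[C@@H]24)CC[C@H]1Br | target

Total step count: 13. Longest linear sequence: 8 (steps 1–7 and 13). The ring A precursor is made in 5 steps (8–12) in parallel.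

**Steps most likely to fail**

Step 13. Ionisation of 19 may end in proton loss from the cation, in isomerisation of the exocyclic enol ether into the ring, or in transfer of bromine to the enol ether, instead of ring closure. The fallback makes the same bond by the known solvolysis of vicinal bromochlorides with an alkyne as internal trap.
- It sets out from 16. DIBAL-H reduction gives 3-[(2S)-3,3-dimethyloxiran-2-yl]propanal F1.
- The Ohira–Bestmann reagent gives (3S)-3-(but-3-yn-1-yl)-2,2-dimethyloxirane F2.
- Li2NiBr4 gives (3R)-3-bromo-2-methylhept-6-yn-2-ol F3.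
- SOCl2 gives (5R)-5-bromo-6-chloro-6-methylhept-1-yne F4.
- Solvolysis in moist hexafluoroisopropanol proceeds by ionisation to the bromonium ion, 6-endo-dig attack of the terminal alkyne carbon on CMe2 and water capture of the vinyl cation. This comes back to the route at 20, which is then isolated and treated with 22 in a separate flask.

Step 6. Hydrogen-atom transfer to the hindered 1,2-disubstituted alkene may be too slow, or may go to C4 and place bromine at C5. The fallback separates regiocontrol from bromine delivery and uses known reactions.
- It sets out from 10. Hydroboration with catecholborane (3 equiv) and RhCl(PPh3)3, in which the lactone carbonyl steers boron to the proximal carbon, gives the C4-catecholboryl compound with its hydroxyl carried as the catechol borate F5.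
- Radical bromination of this B-alkylcatecholborane uses PhSO2Br and di-tert-butyl hyponitrite. The same C4 radical again takes bromine on the lactone face.
- Aqueous work-up comes back to the route at 11.

Step 4. Oxygen attack of the carboxyl group on the gold-activated alkyne (enol lactone formation) may outrun the strained anti closure of rings B and D. Skeletal rearrangement of the enyne is a second possible diversion. The fallback replaces alkyne activation by carbonyl activation.
- It sets out from 7. Markovnikov hydration of the alkyne (Hg(OTf)2 cat., H2O, MeCN) gives (R)-3-methyl-1-(3-oxobutyl)cyclohexa-2,5-diene-1-carboxylic acid F6.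
- MeAlCl2 promotes a ketone–alkene Prins-type cyclisation terminated by the aluminium carboxylate. This gives the C1-hydroxy-C1-methyl lactone F7, whose C1 configuration is of no consequence.
- Dehydration toward the methyl group with the Burgess reagent comes back to the route at 8.

Further compounds
F1 | step 13 | 3-[(2S)-3,3-dimethyloxiran-2-yl]propanal | O=CCC[C@@H]1OC1(C)C
F2 | step 13 | (3S)-3-(but-3-yn-1-yl)-2,2-dimethyloxirane | C#CCC[C@@H]1OC1(C)C
F3 | step 13 | (3R)-3-bromo-2-methylhept-6-yn-2-ol | C#CCC[C@@H](Br)C(C)(C)O
F4 | step 13 | (5R)-5-bromo-6-chloro-6-methylhept-1-yne | C#CCC[C@@H](Br)C(C)(C)Cl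
F5 | step 6 | C4-catecholboryl derivative of 10 with the hydroxyl as catechol borate | O(B1Oc2ccccc2O1)C[C@H]1CC[C@@]23C(=O)O[C@@](C)(CC[C@H]2B2Oc4ccccc4O2)[C@@H]13
F6 | step 4 | (R)-3-methyl-1-(3-oxobutyl)cyclohexa-2,5-diene-1-carboxylic acid | CC(=O)CC[C@@]1(C(=O)O)C=CCC(C)=C1
F7 | step 4 | (3aR,7S,7aR)-1-hydroxy-1,7-dimethyl alkene lactone | CC1(O)CC[C@@]23C(=O)O[C@@](C)(CC=C2)[C@@H]13
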